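**Assumption:** the target has no sp³ stereocentres. "Single enantiomer" is taken to mean the stated (E)-enone and (E)-geranyl alkene geometries. Paeonol, geraniol, methyl chloroformate and 4-hydroxybenzaldehyde are taken as commercial.

## Retrosynthetic overview
1. Disconnect the enone C=C (Claisen–Schmidt) to 3-geranyl-2-hydroxy-4-methoxyacetophenone and 4-hydroxybenzaldehyde.
2. Disconnect the aryl C3–geranyl bond. It comes from direct, phenol-directed ortho C–H geranylation (the proposed new step) of commercial paeonol with an activated geraniol.
3. No rings are formed: the only ring is the aromatic ring already in paeonol. The E-geranyl geometry comes from geraniol, and the E-enone geometry from the thermodynamic aldol condensation.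

## Route

**Step 1**
Reactants: 1 geraniol; 2 methyl chloroformate
Product: 3 geranyl methyl carbonate
Conditions: ClCO2Me, pyridine, cat. DMAP, CH2Cl2, 0 °C → rt, 3 h
Reagents that add atoms: methyl chloroformate, COC(=O)Cl
Why: Acylation of a primary allylic alcohol gives the carbonate, which is a good Pd(0) ionisation substrate. The C=C geometry is untouched, so the E-geranyl unit is carried forward.

**Step 2**
Reactants: 4 paeonol; 3 geranyl methyl carbonate
Product: 5 1-[3-((2E)-3,7-dimethylocta-2,6-dien-1-yl)-2-hydroxy-4-methoxyphenyl]ethan-1-one
Conditions: Pd(PPh3)4 (5 mol%), Et3B (1.2 equiv, 1 M in THF), THF, 50 °C, 16 h, N2. Purify on AgNO3-silica to remove any Z-isomer.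
Reagents that add atoms: geranyl methyl carbonate (3), COC(=O)OC/C=C(\C)CCC=C(C)C. The geranyl group is the only part transferred to the product; Et3B and Pd leave no atoms.
Why: Proposed new method: this is a free-phenol, boron-templated, Pd-catalysed ortho C–H geranylation that makes the C3–geranyl bond directly.
- Et3B converts paeonol into its aryloxy-diethylborinate, which is chelated to the ketone. This masks the oxygen and blocks O-allylation.
- Pd(0) ionises carbonate 3 to the η3-geranyl-Pd cation. The released methoxide opens the chelate to an aryloxy(methoxy)diethylborate, an electron-rich phenoxide equivalent.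
- The borate oxygen and methoxide hold the cationic allyl-Pd in a contact ion pair. The π-allyl is therefore captured at C3, the only position ortho to the bound oxygen, and not at C5.
- Capture occurs at the unsubstituted allyl terminus. This gives the linear (E)-geranyl product with no quaternary branched isomer.
- Any O-geranyl ether formed is re-ionised by Pd(0), so the C-alkylated product is the thermodynamic sink.
- The closest known chemistry is Tsuji–Trost allylation of phenoxides, Et3B-promoted Pd ionisation of allylic alcohols, and ortho-selective C-alkylation of metal phenoxides. It has not been shown for a free 2-hydroxyaryl ketone with a 3,3-disubstituted terpenyl donor where ortho-C3 must beat para-C5 and O-attack.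
- No stereocentre is formed.

**Step 3**
Reactants: 5 acetophenone; 6 4-hydroxybenzaldehyde
Product: 7 xanthoangelol F
Conditions: NaOH (5 equiv), EtOH/H2O 4:1, rt, 48 h; then cold 1 M HCl to pH ≈ 4
Reagents that add atoms: 4-hydroxybenzaldehyde, O=Cc1ccc(O)cc1 (reactant 6, 1.3 equiv); no other reagent leaves atoms.
Why: Claisen–Schmidt aldol condensation of the methyl ketone enolate with the aldehyde, then E1cB dehydration, gives the thermodynamically favoured (E)-chalcone. The geranyl alkenes, aryl methyl ether and free phenols survive the base, and the 2'-OH···O=C chelate disfavours flavanone closure at rt.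

## Compound list
1 | geraniol, (2E)-3,7-dimethylocta-2,6-dien-1-ol | OC/C=C(\C)CCC=C(C)C | starting material
2 | methyl chloroformate | COC(=O)Cl | starting material
3 | geranyl methyl carbonate | COC(=O)OC/C=C(\C)CCC=C(C)C | intermediate
4 | paeonol, 1-(2-hydroxy-4-methoxyphenyl)ethanone | COc1ccc(C(C)=O)c(O)c1 | starting material
5 | 1-[3-geranyl-2-hydroxy-4-methoxyphenyl]ethanone | COc1ccc(C(C)=O)c(O)c1C/C=C(\C)CCC=C(C)C | intermediate
6 | 4-hydroxybenzaldehyde | O=Cc1ccc(O)cc1 | starting material
7 | xanthoangelol F | COc1ccc(C(=O)/C=C/c2ccc(O)cc2)c(O)c1C/C=C(\C)CCC=C(C)C | target

**Total steps:** 3. **Longest linear sequence:** 3 steps (geraniol → 3 → 5 → 7).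

## Three steps most likely to fail
1. **Step 2 (proposed new step).** The risks are O- versus C-allylation, C5 versus C3 selectivity, α-allylation of the ketone, and partial E→Z erosion. The fallback uses known chemistry with a different strategy: directed ortho-metalation.
   - Protect paeonol as its MOM ether, then convert the ketone to its ethylene ketal.
   - Lithiate with s-BuLi/TMEDA at −78 °C between the OMe and OMOM groups, then alkylate with geranyl bromide under CuI catalysis.
   - Remove the ketal and MOM with aqueous HCl/THF to give 5.
2. **Step 3.** Free phenols can give a low-yielding condensation or flavanone formation. The fallback is a protecting-group route: condense 5 with 4-(MOMO)benzaldehyde (made from 6 and MOMCl), then remove the MOM group with PPTS in t-BuOH.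
3. **Step 1.** The geranyl carbonate can ionise or isomerise on silica. The fallback is to skip the carbonate and use geraniol (1) directly in step 2 as the Et3B-activated allylic alcohol (Pd/Et3B ionisation of the alcohol).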